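**Strategy**

Ring C is disconnected at O1–C8a and C2–C3, which divides the flavan into 3,4,5-tris(benzyloxy)benzaldehyde (O1, C2, ring B) and an ortho-fluoroaryl methoxymethyl ketone (C3, C4, C4a, C8a, ring A). The feature exploited is C4, the benzylic CH2 between C3 and ring A: raised for a time to a ketone, it acidifies C3–H for an aldol addition and activates the ortho C8a–F bond for SNAr, while the ring A oxygens at C5 and C7 sit meta to C8a. One operation thus makes both bonds and the complete C6–C3–C6 skeleton. The carbonyl is then transposed from C4 to C3, and one dynamic kinetic hydrogenation sets C2 and C3.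

Key step: step 3

Remark 1: flavan numbering is used (O1, C2, C3, C4, C4a, C5–C8, C8a; ring A = fused benzene ring, ring B = 2-aryl group, ring C = pyran ring).
Remark 2: compounds 1, 3, 7 and 15 are taken as purchasable.
Remark 3: compounds 9–13 are racemic mixtures of stereoisomers, so their SMILES carry no stereodescriptors; both stereocentres of the target are set in step 6.
Remark 4: the sense of induction in step 6 is assigned by analogy with 2-arylcycloalkanones; if a trial run shows the opposite sense, the mirror-image ligand pair is used.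

**Route**

Step 1
Reactants: 1 5-fluororesorcinol (5-fluorobenzene-1,3-diol)
Product: 2 1,3-bis(benzyloxy)-5-fluorobenzene
Conditions: BnBr, K2CO3, DMF, 60 °C
Reagents that add atoms: benzyl bromide, BrCc1ccccc1
Why: Williamson ether synthesis (SN2 on benzyl bromide by both phenoxides) should install the benzyl ethers that protect ring A until the last step.

Step 2
Reactants: 2 1,3-bis(benzyloxy)-5-fluorobenzene; 3 N,2-dimethoxy-N-methylacetamide
Product: 6 1-[2,4-bis(benzyloxy)-6-fluorophenyl]-2-methoxyethan-1-one, via aryllithium 4 (not isolated), via lithium hemiaminal adduct 5 (not isolated)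
Conditions: n-BuLi, THF, −78 °C; then 3, −78 → −30 °C; aq. NH4Cl
Reagents that add atoms: none
Why: Directed ortho-metalation should take place at the C–H flanked by fluorine and a benzyloxy group (the most acidic ring position, kept at −78 °C so that LiF is not lost to an aryne), and aryllithium 4 acylates the Weinreb amide through the chelated adduct 5, which stops at the ketone stage until work-up (Weinreb ketone synthesis).

Step 3
Reactants: 6 1-[2,4-bis(benzyloxy)-6-fluorophenyl]-2-methoxyethan-1-one; 7 3,4,5-tris(benzyloxy)benzaldehyde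
Product: 10 rac-5,7-bis(benzyloxy)-3-methoxy-2-[3,4,5-tris(benzyloxy)phenyl]chroman-4-one, via lithium enolate 8 (not isolated), via lithium aldolate 9 (not isolated)
Conditions: LiN(SiMe3)2 (1.0 equiv), THF, −78 °C; then 7, −78 °C; then DMPU, −78 → 25 °C
Reagents that add atoms: none
Why: LiN(SiMe3)2 gives the chelated (Z)-lithium enolate 8, which adds to aldehyde 7 (crossed aldol addition, C2–C3 bond), and on warming the oxygen of aldolate 9 attacks C8a and expels fluoride from the anionic σ-complex (addition–elimination SNAr, O1–C8a bond). The closest known reaction type is the aldol addition followed by intramolecular SNAr of an alkoxide on an ortho-fluoroaryl ketone, as used for chromanones and related benzo-fused heterocycles. Ring C, the only ring formed, closes in a 6-exo-trig sense by attack of O1 on the aromatic carbon C8a. C2 and C3 are created without control that matters: the (Z)-enolate should favour the syn aldolate and so the 2,3-cis chromanone, C3 can epimerise through its enolate towards the trans isomer, and neither relative nor absolute configuration is needed because step 5 flattens C3 and step 6 resets C2. The selectivity that is needed is arylation of O1 ahead of retro-aldol, dehydration or ring closure through another oxygen, and it is secured by the C4 carbonyl ortho to the single leaving group at C8a, by the two ring A ethers being meta to C8a, by the methyl cap on O3 (no five-membered benzofuranone closure), by one equivalent of base (no alkoxide left to reopen ring C) and by the irreversible SNAr draining the reversible aldol equilibrium.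

Step 4
Reactants: 10 rac-5,7-bis(benzyloxy)-3-methoxy-2-[3,4,5-tris(benzyloxy)phenyl]chroman-4-one
Product: 11 rac-5,7-bis(benzyloxy)-3-methoxy-2-[3,4,5-tris(benzyloxy)phenyl]chroman-4-ol
Conditions: NaBH4, THF/MeOH, 0 → 25 °C
Reagents that add atoms: none
Why: Borohydride reduction of the aryl ketone should give the benzylic alcohol as a mixture of C4 epimers, which is of no consequence because C4 ends as CH2.

Step 5
Reactants: 11 rac-5,7-bis(benzyloxy)-3-methoxy-2-[3,4,5-tris(benzyloxy)phenyl]chroman-4-ol
Product: 13 rac-5,7-bis(benzyloxy)-2-[3,4,5-tris(benzyloxy)phenyl]chroman-3-one, via enol ether 12 (not isolated)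
Conditions: TsOH·H2O (cat.), THF/H2O (10:1), 0.01 M, 45 °C, argon
Reagents that add atoms: water, O
Why: Acid ionises the C4–OH group (the cation is stabilised by O1 and the ethers at C5 and C7), loss of the C3 proton gives enol ether 12 (a 1,2-hydride shift leads to the same O-methyl oxocarbenium ion), and water hydrolyses it to the C3 ketone with loss of methanol, a pinacol-type 1,2-carbonyl transposition of the kind used to make chroman-3-ones from chroman-3,4-diol derivatives; C3 becomes sp2 and C2 stays racemic.

Step 6
Reactants: 13 rac-5,7-bis(benzyloxy)-2-[3,4,5-tris(benzyloxy)phenyl]chroman-3-one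
Product: 14 (2R,3R)-5,7-bis(benzyloxy)-2-[3,4,5-tris(benzyloxy)phenyl]chroman-3-ol
Conditions: H2 (10 atm), trans-RuCl2[(S)-XylBINAP][(S)-DAIPEN] (cat.), KOt-Bu (cat.), i-PrOH/THF, 25 °C
Reagents that add atoms: none
Why: Noyori asymmetric hydrogenation under dynamic kinetic resolution, a known process for racemic α-aryl and α-alkoxy cyclic ketones: KOt-Bu should epimerise C2 (benzylic, α to the ketone and to O1) through the enolate faster than the ketone is reduced, the chiral diphosphine–diamine ruthenium hydride should reduce the (2R)-ketone preferentially (C2 set by the resolution) and deliver hydride to C3 on the face anti to the 2-aryl group (C3 set by catalyst and substrate together), which gives the 2,3-cis (2R,3R) alcohol.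

Step 7
Reactants: 14 (2R,3R)-5,7-bis(benzyloxy)-2-[3,4,5-tris(benzyloxy)phenyl]chroman-3-ol; 15 4-(benzyloxy)-3,5-dimethoxybenzoic acid
Product: 16 (2R,3R)-5,7-bis(benzyloxy)-2-[3,4,5-tris(benzyloxy)phenyl]chroman-3-yl 4-(benzyloxy)-3,5-dimethoxybenzoate
Conditions: DCC, DMAP (cat.), CH2Cl2, 25 °C
Reagents that add atoms: none
Why: Steglich esterification (carbodiimide activation, DMAP as acyl transfer catalyst) should acylate the hindered 3-OH group; the C3–O bond is not broken, so both stereocentres are retained.

Step 8
Reactants: 16 (2R,3R)-5,7-bis(benzyloxy)-2-[3,4,5-tris(benzyloxy)phenyl]chroman-3-yl 4-(benzyloxy)-3,5-dimethoxybenzoate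
Product: 17 epigallocatechin 3-O-(3,5-di-O-methylgallate)
Conditions: H2 (1 atm), Pd(OH)2/C, THF/MeOH, 25 °C
Reagents that add atoms: none
Why: Hydrogenolysis should cleave all six O-benzyl ethers (five on the flavan, one on the benzoate) under neutral conditions, while the ester, the two methyl ethers, the cyclic C2–O1 ether and both stereocentres remain untouched.

**Compound list**

1 | 5-fluororesorcinol (5-fluorobenzene-1,3-diol) | Oc1cc(O)cc(F)c1 | starting material
2 | 1,3-bis(benzyloxy)-5-fluorobenzene | Fc1cc(OCc2ccccc2)cc(OCc2ccccc2)c1 | intermediate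
3 | N,2-dimethoxy-N-methylacetamide (Weinreb amide of methoxyacetic acid) | COCC(=O)N(C)OC | starting material
4 | [2,4-bis(benzyloxy)-6-fluorophenyl]lithium (formed in the flask, not isolated) | [Li]c1c(F)cc(OCc2ccccc2)cc1OCc1ccccc1 | intermediate
5 | lithium 1-[2,4-bis(benzyloxy)-6-fluorophenyl]-2-methoxy-1-[methoxy(methyl)amino]ethan-1-olate (formed in the flask, not isolated) | [Li+].[O-]C(COC)(N(C)OC)c1c(F)cc(OCc2ccccc2)cc1OCc1ccccc1 | intermediate
6 | 1-[2,4-bis(benzyloxy)-6-fluorophenyl]-2-methoxyethan-1-one | COCC(=O)c1c(F)cc(OCc2ccccc2)cc1OCc1ccccc1 | intermediate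
7 | 3,4,5-tris(benzyloxy)benzaldehyde | O=Cc1cc(OCc2ccccc2)c(OCc2ccccc2)c(OCc2ccccc2)c1 | starting material
8 | lithium (Z)-1-[2,4-bis(benzyloxy)-6-fluorophenyl]-2-methoxyethen-1-olate (formed in the flask, not isolated) | [Li+].[O-]/C(=C\OC)c1c(F)cc(OCc2ccccc2)cc1OCc1ccccc1 | intermediate
9 | lithium 3-[2,4-bis(benzyloxy)-6-fluorophenyl]-2-methoxy-3-oxo-1-[3,4,5-tris(benzyloxy)phenyl]propan-1-olate, syn/anti mixture, racemic (formed in the flask, not isolated) | [Li+].[O-]C(c1cc(OCc2ccccc2)c(OCc2ccccc2)c(OCc2ccccc2)c1)C(OC)C(=O)c1c(F)cc(OCc2ccccc2)cc1OCc1ccccc1 | intermediate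
10 | rac-5,7-bis(benzyloxy)-3-methoxy-2-[3,4,5-tris(benzyloxy)phenyl]chroman-4-one, mixture of 2,3-cis and 2,3-trans isomers | COC1C(c2cc(OCc3ccccc3)c(OCc3ccccc3)c(OCc3ccccc3)c2)Oc2cc(OCc3ccccc3)cc(OCc3ccccc3)c2C1=O | intermediate
11 | rac-5,7-bis(benzyloxy)-3-methoxy-2-[3,4,5-tris(benzyloxy)phenyl]chroman-4-ol, mixture of diastereomers | COC1C(c2cc(OCc3ccccc3)c(OCc3ccccc3)c(OCc3ccccc3)c2)Oc2cc(OCc3ccccc3)cc(OCc3ccccc3)c2C1O | intermediate
12 | rac-5,7-bis(benzyloxy)-3-methoxy-2-[3,4,5-tris(benzyloxy)phenyl]-2H-chromene (enol ether, formed in the flask, not isolated) | COC1=Cc2c(OCc3ccccc3)cc(OCc3ccccc3)cc2OC1c1cc(OCc2ccccc2)c(OCc2ccccc2)c(OCc2ccccc2)c1 | intermediate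
13 | rac-5,7-bis(benzyloxy)-2-[3,4,5-tris(benzyloxy)phenyl]chroman-3-one | O=C1Cc2c(OCc3ccccc3)cc(OCc3ccccc3)cc2OC1c1cc(OCc2ccccc2)c(OCc2ccccc2)c(OCc2ccccc2)c1 | intermediate
14 | (2R,3R)-5,7-bis(benzyloxy)-2-[3,4,5-tris(benzyloxy)phenyl]chroman-3-ol (2,3-cis; penta-O-benzyl-epigallocatechin) | O[C@@H]1Cc2c(OCc3ccccc3)cc(OCc3ccccc3)cc2O[C@@H]1c1cc(OCc2ccccc2)c(OCc2ccccc2)c(OCc2ccccc2)c1 | intermediate
15 | 4-(benzyloxy)-3,5-dimethoxybenzoic acid | COc1cc(C(=O)O)cc(OC)c1OCc1ccccc1 | starting material
16 | (2R,3R)-5,7-bis(benzyloxy)-2-[3,4,5-tris(benzyloxy)phenyl]chroman-3-yl 4-(benzyloxy)-3,5-dimethoxybenzoate | COc1cc(C(=O)O[C@@H]2Cc3c(OCc4ccccc4)cc(OCc4ccccc4)cc3O[C@@H]2c2cc(OCc3ccccc3)c(OCc3ccccc3)c(OCc3ccccc3)c2)cc(OC)c1OCc1ccccc1 | intermediate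
17 | epigallocatechin 3-O-(3,5-di-O-methylgallate), (2R,3R) | COc1cc(C(=O)O[C@@H]2Cc3c(O)cc(O)cc3O[C@@H]2c2cc(O)c(O)c(O)c2)cc(OC)c1O | target

**Step count and risks**

Total step count: 8. Longest linear sequence: 8 steps (1 → 17); the building blocks 3, 7 and 15 enter as purchased compounds.

Steps most likely to fail:

Step 6. Epimerisation at C2 may be slower than reduction, so that the hydrogenation becomes a plain kinetic resolution, or the catalyst may discriminate the two ketone enantiomers poorly. The fallback sets out from 13: reduction with LiBH(s-Bu)3 in THF at −78 °C (hydride anti to the 2-aryl group) should give the racemic 2,3-cis alcohol, that is 14 together with its mirror image (2S,3S)-5,7-bis(benzyloxy)-2-[3,4,5-tris(benzyloxy)phenyl]chroman-3-ol F4. The two are separated by preparative chromatography on a chiral stationary phase, and the route is rejoined at 14. F4 can be returned to 13 by Dess–Martin oxidation, since the ketone racemises with Et3N.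

Step 5. The C4 cation may be intercepted by ring A of a second molecule (Friedel–Crafts oligomerisation), or the enol ether may be oxidised by air to a flavylium salt. The fallback sets out from 10: condensation with TsNHNH2 (EtOH, cat. AcOH, reflux) should give the tosylhydrazone F3. Its sodium salt (NaH, toluene, 110 °C, aprotic Bamford–Stevens reaction) loses sulfinate and N2, and the carbene undergoes a 1,2-hydride shift from C3 to give enol ether 12 without any cation at C4. Hydrolysis of 12 with oxalic acid in wet THF rejoins the route at 13.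

Step 3. The lithium aldolate may revert by retro-aldol cleavage faster than its oxygen attacks C8a, or surplus amide base may reopen ring C of the product by β-elimination of the phenoxide. The fallback sets out from 6: TMSOTf and Et3N (CH2Cl2, 0 °C) should give the (Z)-trimethylsilyl enol ether F1. With 7 and anhydrous CsF in DMF at 25 °C, fluoride releases the enolate, which adds to 7 to give the caesium aldolate F2. This more nucleophilic, amide-free alkoxide closes ring C by SNAr, and the fluoride it expels carries the chain; the route is rejoined at 10. Both bonds are still made in one operation.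

Further compounds
F1 | step 3 | (Z)-{1-[2,4-bis(benzyloxy)-6-fluorophenyl]-2-methoxyethenyl}oxy(trimethyl)silane | C[Si](C)(C)O/C(=C\OC)c1c(F)cc(OCc2ccccc2)cc1OCc1ccccc1
F2 | step 3 | caesium 3-[2,4-bis(benzyloxy)-6-fluorophenyl]-2-methoxy-3-oxo-1-[3,4,5-tris(benzyloxy)phenyl]propan-1-olate (racemic, syn/anti mixture) | [Cs+].[O-]C(c1cc(OCc2ccccc2)c(OCc2ccccc2)c(OCc2ccccc2)c1)C(OC)C(=O)c1c(F)cc(OCc2ccccc2)cc1OCc1ccccc1
F3 | step 5 | N'-{5,7-bis(benzyloxy)-3-methoxy-2-[3,4,5-tris(benzyloxy)phenyl]chroman-4-ylidene}-4-methylbenzenesulfonohydrazide (racemic, mixture of isomers) | COC1C(c2cc(OCc3ccccc3)c(OCc3ccccc3)c(OCc3ccccc3)c2)Oc2cc(OCc3ccccc3)cc(OCc3ccccc3)c2C1=NNS(=O)(=O)c1ccc(C)cc1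
F4 | step 6 | (2S,3S)-5,7-bis(benzyloxy)-2-[3,4,5-tris(benzyloxy)phenyl]chroman-3-ol | O[C@H]1Cc2c(OCc3ccccc3)cc(OCc3ccccc3)cc2O[C@H]1c1cc(OCc2ccccc2)c(OCc2ccccc2)c(OCc2ccccc2)c1
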